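Over the 2.5 h asked for, two flasks are to be forecast from two shorter runs.

all flasks: electrophile 0.20 M

| flask | free base | protonated nucleophile | remark | time |
|---|---|---|---|---|
| west | 0.12 M | 0.24 M | run made earlier |  |
| north | 0.20 M | 0.24 M | run made earlier |  |
| summer | 0.160 M | 0.240 M |  | 2.5 h |
| noon | 0.240 M | 0.240 M |  | 2.5 h |

- west (time / min: electrophile / %, target / %): 4.00: 72.3, 0.2; 12.0: 67.3, 0.5; 20.0: 67.5, 0.6; 30.0: 67.0, 0.6; 50.0: 66.2, 1.4; 60.0: 65.9, 1.1; 80.0: 65.2, 1.0
- north (time / min: electrophile / %, target / %): 4.00: 72.5, 0.5; 12.0: 68.5, 0.2; 20.0: 67.8, 0.6; 30.0: 67.4, 0.7; 50.0: 66.8, 0.6; 60.0: 65.2, 1.1; 80.0: 65.0, 1.1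

(standard deviation of a reading: 0.3 percentage points)

* part of the electrophile that has reacted at the end, summer
* part of the electrophile that has reacted at the end, noon
* what raising the concentration of free base from its lowest to its highest value here does to the part of the electrophile that has reacted (changes below 5 percentage points count as none) (it rises / no change / it falls)

- a species is counted by the electrophile in it: one side product counts as two
- what was read earlier has a scatter of 0.3 percentage points, one standard deviation
- reactions considered so far: nucleophile + acid set free <-> protonated nucleophile; electrophile + nucleophile -> acid set free + target; electrophile + target -> side product; electrophile <-> dormant form; acid set free + free base <-> salt of the base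
- what has gone from electrophile into another species counts as reacted, even if it can come back

In the first 4.00 min, the mean electrophile of the west and north runs falls by 28 percentage points, while target stays near the scatter. By 12.0 min a knee has passed: the mean stands at 67.9%, and by 80.0 min it has sunk only 2.8 points further, over 68.0 min. Run back to the start, this slow line gives the free share 68.4%, the part of the electrophile left unbound once its split with the dormant form has set in and nothing else has formed. An even split, the zero of this scale, would leave as much dormant as free, but these readings give 68.4% free against 31.6% dormant, so they lean towards the free side. At 4.00 min the mean still lies 4.2 points above the line, which reads as a half-life of 1.37 min, far shorter than the asked time: a fast pre-equilibrium.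

Continued to 2.5 h, the line adds a slow loss of 6.2 points, so this reckoning puts the reacted part, dormant form counted, at 37.8%. At 80.0 min, west reads 65.2% and north 65.0%, a gap smaller than the scatter of 0.3 points, so this reckoning takes the same figure for summer and noon.

The forecast gives 37.7% (36% to 40%) for summer, 38.2% (36% to 42%) for noon and the trend no change, observing: “West and north agree within scatter”.

The flasks give 38.3% for summer and 39.5% for noon, a difference of 1.1 points, so the trend is no change.

    nucleophile + acid set free ⇌ protonated nucleophile, settled at all times (K = 3400 L mol⁻¹)
    electrophile + nucleophile → acid set free + target (k = 2.80 L mol⁻¹ h⁻¹)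
    electrophile + target → side product (k = 13.0 L mol⁻¹ h⁻¹)
    electrophile ⇌ dormant form (K = 0.470, k = 9.40 h⁻¹)
    acid set free + free base ⇌ salt of the base (K = 22000 L mol⁻¹, k = 14.0 L mol⁻¹ h⁻¹)

At 2.50 h, summer holds 61.7% electrophile and 29.0% dormant form, a free share of 68.0% against the 68.4% read from the runs, and its slow term, the reacted part less 31.6%, is 6.7 points against the reckoned 6.2 points. The neighbouring flask, noon with 0.96 M of protonated nucleophile, holds 53.9% and 25.5%, a free share of 67.9%, but its slow term is 15 points, against 7.9 points in noon. The neighbour ends at 46.1%, above the forecast's upper end of 42% for noon. The answer for noon has moved by 5 points at 0.725 M of protonated nucleophile.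

(The numbers in the tables are simulated on assumed constants; scatter was added.)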